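The target is divided at the C2–C7 bond joining its two trans-2,3-diaryl-2,3-dihydrobenzofurans, and each heterocycle is closed at its aryl C7a–O1 bond. The key step uses the substitution of ring C of the inner unit (the one carrying the 2,4-dihydroxyphenyl group), where O1 sits on C7a and the outer unit on the adjacent C7: a lithium alkoxide adding to a C7a–C7 aryne closes the dihydrofuran and leaves the aryl anion exactly at C7, where iodine installs the coupling handle. Its precursor is a (1R,2R)-1,2,2-triarylethanol carrying a 2-chloro-6-methoxyphenyl group, reached by two ketone α-arylations and one hydrogenation with dynamic kinetic resolution; the same sequence then builds the outer unit.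

Key step: step 4

Ring names: ring C is the benzo ring of the inner dihydrobenzofuran, ring A the benzo ring of the outer, stilbene-bearing one; locants O1, C2, C3, C3a, C4–C7, C7a are those of each 2,3-dihydrobenzofuran.

Remark: 2-bromo-3-chloroanisole and 3-chloro-5-methoxybenzaldehyde are taken as catalogue compounds, and the facial sense of the hydrogenation catalyst is assigned by analogy with simple aryl ketones; its mirror-image form would be used if the sense proved opposite.

Step 1
Reactants: 1 1-(2,4-dimethoxyphenyl)ethan-1-one (2',4'-dimethoxyacetophenone); 2 2-bromo-1-chloro-3-methoxybenzene (2-bromo-3-chloroanisole)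
Product: 3 2-(2-chloro-6-methoxyphenyl)-1-(2,4-dimethoxyphenyl)ethan-1-one
Conditions: Pd2(dba)3 (2 mol%), Xantphos (5 mol%), NaOtBu (1.3 equiv), toluene, 80 °C
Reagents that add atoms: none
Why: Palladium-catalysed α-arylation of a methyl ketone enolate (Buchwald–Hartwig–Miura reaction) should couple at the C–Br bond of 2 while a wide-bite-angle bisphosphine leaves the C–Cl bond alone, and the 2,6-disubstituted aryl group now on the α-carbon blocks a second arylation by 2.

Step 2
Reactants: 3 2-(2-chloro-6-methoxyphenyl)-1-(2,4-dimethoxyphenyl)ethan-1-one; 4 1-bromo-3,5-dimethoxybenzene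
Product: 5 (±)-2-(2-chloro-6-methoxyphenyl)-1-(2,4-dimethoxyphenyl)-2-(3,5-dimethoxyphenyl)ethan-1-one
Conditions: Pd2(dba)3 (2 mol%), Xantphos (5 mol%), NaOtBu (1.3 equiv), toluene, 80 °C
Reagents that add atoms: none
Why: The same palladium-catalysed enolate arylation should join the unhindered bromide 4 to the benzylic enolate of 3, and the new α-stereocentre is left racemic on purpose because it is configurationally labile next to the carbonyl and is fixed only in step 3.

Step 3
Reactants: 5 (±)-2-(2-chloro-6-methoxyphenyl)-1-(2,4-dimethoxyphenyl)-2-(3,5-dimethoxyphenyl)ethan-1-one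
Product: 6 (1R,2R)-2-(2-chloro-6-methoxyphenyl)-1-(2,4-dimethoxyphenyl)-2-(3,5-dimethoxyphenyl)ethan-1-ol
Conditions: RuCl2[(S)-xylbinap][(S)-daipen] (1 mol%), KOtBu (20 mol%), H2 (10 atm), iPrOH–THF, 30 °C
Reagents that add atoms: none
Why: In this Noyori asymmetric hydrogenation with dynamic kinetic resolution the base equilibrates the enantiomers of 5 through the enolate, the catalyst should fix C1 as R by hydride delivery to one carbonyl face as with simple aryl ketones, and the 2R enantiomer should be reduced faster because it can hold the bulky 2-chloro-6-methoxyphenyl group anti to the incoming hydride (Felkin–Anh), so both stereocentres are set together as (1R,2R) and any minor diastereomer is removed by chromatography.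

Step 4
Reactants: 6 (1R,2R)-2-(2-chloro-6-methoxyphenyl)-1-(2,4-dimethoxyphenyl)-2-(3,5-dimethoxyphenyl)ethan-1-ol
Product: 9 (2R,3R)-2-(2,4-dimethoxyphenyl)-3-(3,5-dimethoxyphenyl)-7-iodo-4-methoxy-2,3-dihydro-1-benzofuran, via aryne alkoxide 7 (not isolated), via 7-lithio dihydrobenzofuran 8 (not isolated)
Conditions: lithium 2,2,6,6-tetramethylpiperidide (2.2 equiv), THF, −78 °C, then −40 °C; recool to −78 °C, I2 (1.3 equiv) in THF; aq. Na2S2O3
Reagents that add atoms: iodine, II
Why: The amide base first forms the lithium alkoxide and then removes the only hydrogen ortho to chlorine; on warming, the ortho-chloroaryllithium expels LiCl to give aryne 7 across the future C7a–C7 bond, the tethered alkoxide adds to the nearer aryne carbon to make the aryl C7a–O1 bond, and the aryllithium 8 left at C7 is iodinated. The closest known reaction type is the base-induced benzyne cyclisation of haloarenes carrying a tethered alkoxide (anionic benzyne cyclisation) with electrophilic quench of the resulting aryl anion. The ring closes in the 5-exo-dig mode, the only one the two-carbon tether permits, so oxygen goes to C7a and the anion to C7. No stereocentre is created: the carbinol C–O bond is never broken, so C2 keeps its configuration and the (1R,2R) alcohol gives the trans (2R,3R) ring. The step needs metalation next to chlorine only, in competition with the C–H bonds flanked by two methoxy groups on the two spectator rings and with the doubly benzylic C–H; this is secured by the single ortho hydrogen, whose lithiation alone is made irreversible by LiCl loss, by the adjacent alkoxide, which disfavours a second negative charge at the benzylic carbon, and by using just over two equivalents of base with a cold iodine quench.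

Step 5
Reactants: 9 (2R,3R)-2-(2,4-dimethoxyphenyl)-3-(3,5-dimethoxyphenyl)-7-iodo-4-methoxy-2,3-dihydro-1-benzofuran
Product: 11 1-[(2R,3R)-2-(2,4-dimethoxyphenyl)-3-(3,5-dimethoxyphenyl)-4-methoxy-2,3-dihydro-1-benzofuran-7-yl]ethan-1-one, via arylmagnesium chloride 10 (not isolated)
Conditions: iPrMgCl·LiCl (1.1 equiv), THF, −20 °C; then N-methoxy-N-methylacetamide (1.5 equiv), −20 °C to rt; aq. NH4Cl
Reagents that add atoms: N-methoxy-N-methylacetamide, CC(=O)N(C)OC
Why: Iodine–magnesium exchange should be fast for an aryl iodide ortho to an ether oxygen, and the arylmagnesium 10 adds once to the Weinreb amide, whose chelated adduct collapses to the methyl ketone only on work-up (Weinreb ketone synthesis), with no stereocentre touched.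

Step 6
Reactants: 12 3-chloro-5-methoxybenzaldehyde; 13 diethyl (4-methoxybenzyl)phosphonate
Product: 14 1-chloro-3-methoxy-5-[(E)-2-(4-methoxyphenyl)ethenyl]benzene
Conditions: KOtBu (1.2 equiv), THF, 0 °C to rt
Reagents that add atoms: none
Why: Horner–Wadsworth–Emmons olefination of an aromatic aldehyde with a benzylic phosphonate carbanion should give the E-stilbene selectively.

Step 7
Reactants: 14 1-chloro-3-methoxy-5-[(E)-2-(4-methoxyphenyl)ethenyl]benzene
Product: 16 2-bromo-1-chloro-3-methoxy-5-[(E)-2-(4-methoxyphenyl)ethenyl]benzene, via aryllithium 15 (not isolated)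
Conditions: lithium 2,2,6,6-tetramethylpiperidide (1.1 equiv), THF, −78 °C; then BrCl2C–CCl2Br (1.2 equiv), −78 °C to rt
Reagents that add atoms: 1,2-dibromo-1,1,2,2-tetrachloroethane, BrC(Cl)(Cl)C(Cl)(Cl)Br
Why: In this directed ortho-lithiation the C–H flanked by chlorine and methoxy is the most acidic site and is removed by the hindered amide at −78 °C, where aryllithium 15 does not yet lose LiCl, and the positive-bromine donor brominates it without adding to the stilbene double bond.

Step 8
Reactants: 11 1-[(2R,3R)-2-(2,4-dimethoxyphenyl)-3-(3,5-dimethoxyphenyl)-4-methoxy-2,3-dihydro-1-benzofuran-7-yl]ethan-1-one; 16 2-bromo-1-chloro-3-methoxy-5-[(E)-2-(4-methoxyphenyl)ethenyl]benzene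
Product: 17 2-{2-chloro-6-methoxy-4-[(E)-2-(4-methoxyphenyl)ethenyl]phenyl}-1-[(2R,3R)-2-(2,4-dimethoxyphenyl)-3-(3,5-dimethoxyphenyl)-4-methoxy-2,3-dihydro-1-benzofuran-7-yl]ethan-1-one
Conditions: Pd2(dba)3 (3 mol%), Xantphos (7 mol%), K3PO4 (2.5 equiv), toluene, 90 °C
Reagents that add atoms: none
Why: This is the palladium-catalysed methyl ketone α-arylation of step 1, run with the milder base K3PO4 to spare the C3–H of the existing dihydrofuran, and neither the C–Cl bond nor the stilbene should be engaged by this catalyst.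

Step 9
Reactants: 17 the ketone of step 8; 4 1-bromo-3,5-dimethoxybenzene
Product: 18 2-{2-chloro-6-methoxy-4-[(E)-2-(4-methoxyphenyl)ethenyl]phenyl}-1-[(2R,3R)-2-(2,4-dimethoxyphenyl)-3-(3,5-dimethoxyphenyl)-4-methoxy-2,3-dihydro-1-benzofuran-7-yl]-2-(3,5-dimethoxyphenyl)ethan-1-one (both epimers at the new α-carbon)
Conditions: Pd2(dba)3 (3 mol%), Xantphos (7 mol%), K3PO4 (2.5 equiv), toluene, 90 °C
Reagents that add atoms: none
Why: This second palladium-catalysed α-arylation parallels step 2, and the new α-centre forms as a pair of epimers that interconvert by enolisation and is fixed in step 10.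

Step 10
Reactants: 18 the triaryl ketone of step 9
Product: 19 (1R,2R)-2-{2-chloro-6-methoxy-4-[(E)-2-(4-methoxyphenyl)ethenyl]phenyl}-1-[(2R,3R)-2-(2,4-dimethoxyphenyl)-3-(3,5-dimethoxyphenyl)-4-methoxy-2,3-dihydro-1-benzofuran-7-yl]-2-(3,5-dimethoxyphenyl)ethan-1-ol
Conditions: RuCl2[(S)-xylbinap][(S)-daipen] (2 mol%), KOtBu (20 mol%), H2 (10 atm), iPrOH–THF, 30 °C
Reagents that add atoms: none
Why: As in step 3, Noyori hydrogenation with dynamic kinetic resolution should set the carbinol carbon as R under catalyst control irrespective of the remote stereocentres and select the 2R epimer of the equilibrating ketone by Felkin–Anh matching, while this ruthenium diphosphine–diamine catalyst reduces C=O and leaves the stilbene C=C and the C–Cl bond intact.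

Step 11
Reactants: 19 the (1R,2R) alcohol of step 10
Product: 22 (2R,3R)-7-{(2R,3R)-3-(3,5-dimethoxyphenyl)-4-methoxy-6-[(E)-2-(4-methoxyphenyl)ethenyl]-2,3-dihydro-1-benzofuran-2-yl}-2-(2,4-dimethoxyphenyl)-3-(3,5-dimethoxyphenyl)-4-methoxy-2,3-dihydro-1-benzofuran (heptamethyl ether of the target), via aryne alkoxide 20 (not isolated), via 7-lithio bis-dihydrobenzofuran 21 (not isolated)
Conditions: lithium 2,2,6,6-tetramethylpiperidide (2.2 equiv), THF, −78 to −30 °C; H2O
Reagents that add atoms: none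
Why: This repeats the anionic aryne cyclisation of step 4 on ring A: the amide removes the only hydrogen ortho to chlorine, LiCl is lost, the tethered lithium alkoxide closes the outer dihydrofuran 5-exo with retention at the carbinol carbon to give the trans (2R,3R) ring, and aryllithium 21 is simply protonated on work-up.

Step 12
Reactants: 22 the heptamethyl ether of step 11
Product: 23 CNP0217875.2, 4-[(2R,3R)-7-{(2R,3R)-3-(3,5-dihydroxyphenyl)-4-hydroxy-6-[(E)-2-(4-hydroxyphenyl)ethenyl]-2,3-dihydro-1-benzofuran-2-yl}-3-(3,5-dihydroxyphenyl)-4-hydroxy-2,3-dihydro-1-benzofuran-2-yl]benzene-1,3-diol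
Conditions: BBr3 (25 equiv), CH2Cl2, −78 °C to rt; MeOH, then H2O
Reagents that add atoms: none
Why: Lewis-acid cleavage of aryl methyl ethers with BBr3 is the usual global deprotection of permethylated oligostilbenes; the C3 stereocentres are never ionised, and because both rings are trans, the thermodynamically preferred arrangement, any reversible opening at a benzylic C2–O1 bond should reclose to the same diastereomer.

Compound list
1 | 1-(2,4-dimethoxyphenyl)ethan-1-one | CC(=O)c1ccc(OC)cc1OC | starting material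
2 | 2-bromo-1-chloro-3-methoxybenzene | COc1cccc(Cl)c1Br | starting material
3 | 2-(2-chloro-6-methoxyphenyl)-1-(2,4-dimethoxyphenyl)ethan-1-one | COc1cccc(Cl)c1CC(=O)c1ccc(OC)cc1OC | intermediate
4 | 1-bromo-3,5-dimethoxybenzene | COc1cc(Br)cc(OC)c1 | starting material
5 | (±)-2-(2-chloro-6-methoxyphenyl)-1-(2,4-dimethoxyphenyl)-2-(3,5-dimethoxyphenyl)ethan-1-one | COc1cccc(Cl)c1C(c1cc(OC)cc(OC)c1)C(=O)c1ccc(OC)cc1OC | intermediate
6 | (1R,2R)-2-(2-chloro-6-methoxyphenyl)-1-(2,4-dimethoxyphenyl)-2-(3,5-dimethoxyphenyl)ethan-1-ol | COc1cccc(Cl)c1[C@@H](c1cc(OC)cc(OC)c1)[C@@H](O)c1ccc(OC)cc1OC | intermediate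
7 | lithium (1R,2R)-1-(2,4-dimethoxyphenyl)-2-(3,5-dimethoxyphenyl)-2-(6-methoxy-2,3-didehydrophenyl)ethan-1-olate (aryne) | COC1=C([C@@H](c2cc(OC)cc(OC)c2)[C@@H](O[Li])c2ccc(OC)cc2OC)C#CC=C1 | intermediate
8 | [(2R,3R)-2-(2,4-dimethoxyphenyl)-3-(3,5-dimethoxyphenyl)-4-methoxy-2,3-dihydro-1-benzofuran-7-yl]lithium | [Li]c1ccc(OC)c2c1O[C@@H](c1ccc(OC)cc1OC)[C@@H]2c1cc(OC)cc(OC)c1 | intermediate
9 | (2R,3R)-2-(2,4-dimethoxyphenyl)-3-(3,5-dimethoxyphenyl)-7-iodo-4-methoxy-2,3-dihydro-1-benzofuran | Ic1ccc(OC)c2c1O[C@@H](c1ccc(OC)cc1OC)[C@@H]2c1cc(OC)cc(OC)c1 | intermediate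
10 | [(2R,3R)-2-(2,4-dimethoxyphenyl)-3-(3,5-dimethoxyphenyl)-4-methoxy-2,3-dihydro-1-benzofuran-7-yl]magnesium chloride | Cl[Mg]c1ccc(OC)c2c1O[C@@H](c1ccc(OC)cc1OC)[C@@H]2c1cc(OC)cc(OC)c1 | intermediate
11 | 1-[(2R,3R)-2-(2,4-dimethoxyphenyl)-3-(3,5-dimethoxyphenyl)-4-methoxy-2,3-dihydro-1-benzofuran-7-yl]ethan-1-one | CC(=O)c1ccc(OC)c2c1O[C@@H](c1ccc(OC)cc1OC)[C@@H]2c1cc(OC)cc(OC)c1 | intermediate
12 | 3-chloro-5-methoxybenzaldehyde | COc1cc(Cl)cc(C=O)c1 | starting material
13 | diethyl (4-methoxybenzyl)phosphonate | CCOP(=O)(Cc1ccc(OC)cc1)OCC | starting material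
14 | 1-chloro-3-methoxy-5-[(E)-2-(4-methoxyphenyl)ethenyl]benzene | COc1ccc(/C=C/c2cc(Cl)cc(OC)c2)cc1 | intermediate
15 | {2-chloro-6-methoxy-4-[(E)-2-(4-methoxyphenyl)ethenyl]phenyl}lithium | COc1ccc(/C=C/c2cc(Cl)c([Li])c(OC)c2)cc1 | intermediate
16 | 2-bromo-1-chloro-3-methoxy-5-[(E)-2-(4-methoxyphenyl)ethenyl]benzene | COc1ccc(/C=C/c2cc(Cl)c(Br)c(OC)c2)cc1 | intermediate
17 | 2-{2-chloro-6-methoxy-4-[(E)-2-(4-methoxyphenyl)ethenyl]phenyl}-1-[(2R,3R)-2-(2,4-dimethoxyphenyl)-3-(3,5-dimethoxyphenyl)-4-methoxy-2,3-dihydro-1-benzofuran-7-yl]ethan-1-one | COc1cc(/C=C/c2ccc(OC)cc2)cc(Cl)c1CC(=O)c1ccc(OC)c2c1O[C@@H](c1ccc(OC)cc1OC)[C@@H]2c1cc(OC)cc(OC)c1 | intermediate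
18 | 2-{2-chloro-6-methoxy-4-[(E)-2-(4-methoxyphenyl)ethenyl]phenyl}-1-[(2R,3R)-2-(2,4-dimethoxyphenyl)-3-(3,5-dimethoxyphenyl)-4-methoxy-2,3-dihydro-1-benzofuran-7-yl]-2-(3,5-dimethoxyphenyl)ethan-1-one, both α-epimers | COc1cc(/C=C/c2ccc(OC)cc2)cc(Cl)c1C(c1cc(OC)cc(OC)c1)C(=O)c1ccc(OC)c2c1O[C@@H](c1ccc(OC)cc1OC)[C@@H]2c1cc(OC)cc(OC)c1 | intermediate
19 | (1R,2R)-2-{2-chloro-6-methoxy-4-[(E)-2-(4-methoxyphenyl)ethenyl]phenyl}-1-[(2R,3R)-2-(2,4-dimethoxyphenyl)-3-(3,5-dimethoxyphenyl)-4-methoxy-2,3-dihydro-1-benzofuran-7-yl]-2-(3,5-dimethoxyphenyl)ethan-1-ol | COc1cc(/C=C/c2ccc(OC)cc2)cc(Cl)c1[C@@H](c1cc(OC)cc(OC)c1)[C@@H](O)c1ccc(OC)c2c1O[C@@H](c1ccc(OC)cc1OC)[C@@H]2c1cc(OC)cc(OC)c1 | intermediate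
20 | lithium alkoxide of 19 with ring A as its 2,3-aryne (chlorine and the adjacent hydrogen removed) | COC1=C([C@@H](c2cc(OC)cc(OC)c2)[C@@H](O[Li])c2ccc(OC)c3c2O[C@@H](c2ccc(OC)cc2OC)[C@@H]3c2cc(OC)cc(OC)c2)C#CC(/C=C/c2ccc(OC)cc2)=C1 | intermediate
21 | 7-lithio derivative of 22 (lithium on C7 of the outer dihydrobenzofuran) | COc1ccc(/C=C/c2cc(OC)c3c(c2[Li])O[C@@H](c2ccc(OC)c4c2O[C@@H](c2ccc(OC)cc2OC)[C@@H]4c2cc(OC)cc(OC)c2)[C@@H]3c2cc(OC)cc(OC)c2)cc1 | intermediate
22 | (2R,3R)-7-{(2R,3R)-3-(3,5-dimethoxyphenyl)-4-methoxy-6-[(E)-2-(4-methoxyphenyl)ethenyl]-2,3-dihydro-1-benzofuran-2-yl}-2-(2,4-dimethoxyphenyl)-3-(3,5-dimethoxyphenyl)-4-methoxy-2,3-dihydro-1-benzofuran | COc1ccc(/C=C/c2cc(OC)c3c(c2)O[C@@H](c2ccc(OC)c4c2O[C@@H](c2ccc(OC)cc2OC)[C@@H]4c2cc(OC)cc(OC)c2)[C@@H]3c2cc(OC)cc(OC)c2)cc1 | intermediate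
23 | CNP0217875.2, 4-[(2R,3R)-7-{(2R,3R)-3-(3,5-dihydroxyphenyl)-4-hydroxy-6-[(E)-2-(4-hydroxyphenyl)ethenyl]-2,3-dihydro-1-benzofuran-2-yl}-3-(3,5-dihydroxyphenyl)-4-hydroxy-2,3-dihydro-1-benzofuran-2-yl]benzene-1,3-diol | Oc1ccc(/C=C/c2cc(O)c3c(c2)O[C@@H](c2ccc(O)c4c2O[C@@H](c2ccc(O)cc2O)[C@@H]4c2cc(O)cc(O)c2)[C@@H]3c2cc(O)cc(O)c2)cc1 | target

Total step count: 12. Longest linear sequence: 10 steps (steps 1–5 and 8–12, from 1 to 23); steps 6–7 form the side branch to 16.

Steps most likely to fail

Step 4. The C7 aryllithium may be lost by proton transfer from the liberated amine or from the C–H bonds lying between two methoxy groups before iodine arrives, or metalation may compete at those sites, so that iodine is lost or misplaced. The fallback sets out from 1 and returns at 9, and it triggers the same aryne by bromine–lithium exchange instead of deprotonation, with no amine present. Ketone 1 is arylated with 4 under the conditions of step 1 to give 1-(2,4-dimethoxyphenyl)-2-(3,5-dimethoxyphenyl)ethan-1-one F1. Purchased 4-bromo-3-chloroanisole is lithiated between methoxy and chlorine (lithium diisopropylamide, THF, −78 °C) to (3-bromo-2-chloro-6-methoxyphenyl)lithium F2 and quenched with I2 to give 1-bromo-2-chloro-3-iodo-4-methoxybenzene F3. Palladium-catalysed α-arylation of F1 with F3 at the C–I bond (Pd2(dba)3, Xantphos, NaOtBu, toluene, 60 °C) gives (±)-2-(3-bromo-2-chloro-6-methoxyphenyl)-1-(2,4-dimethoxyphenyl)-2-(3,5-dimethoxyphenyl)ethan-1-one F4, and hydrogenation as in step 3 gives (1R,2R)-2-(3-bromo-2-chloro-6-methoxyphenyl)-1-(2,4-dimethoxyphenyl)-2-(3,5-dimethoxyphenyl)ethan-1-ol F5. Methyllithium (1 equiv) followed by tert-butyllithium (2 equiv) at −100 °C in THF converts F5 into lithium (1R,2R)-2-(2-chloro-3-lithio-6-methoxyphenyl)-1-(2,4-dimethoxyphenyl)-2-(3,5-dimethoxyphenyl)ethan-1-olate F6, which on warming to −40 °C loses LiCl to aryne 7, cyclises to 8 and is quenched with I2 to give 9.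

Step 3. The hindered, electron-rich ketone may be hydrogenated slowly, or the catalyst may discriminate poorly between the two α-epimers, giving low diastereoselectivity. The fallback sets out from 5 and returns at 6, and it replaces catalyst control by substrate control followed by resolution. Reduction of 5 with LiAlH4 in THF at −78 °C under Felkin–Anh control should give the racemic like-configured alcohol, that is 6 together with (1S,2S)-2-(2-chloro-6-methoxyphenyl)-1-(2,4-dimethoxyphenyl)-2-(3,5-dimethoxyphenyl)ethan-1-ol F7. The two are separated by preparative chromatography on a chiral stationary phase, and F7 is oxidised back to 5 with Dess–Martin periodinane and recycled.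

Step 11. The longer exposure of the finished inner dihydrofuran to the amide base may remove its C3–H and expel the phenoxide, opening the ring. The fallback sets out from 19 and returns at 22, and it closes the outer ring without strong base by palladium-catalysed intramolecular C–O coupling of the aryl chloride with the secondary alcohol (Pd(OAc)2, 2-(di-tert-butylphosphino)-1,1'-binaphthyl, Cs2CO3, toluene, 70 °C). This also proceeds with retention at the carbinol carbon and makes no new compound (F0).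

Further compounds
F1 | step 4 | 1-(2,4-dimethoxyphenyl)-2-(3,5-dimethoxyphenyl)ethan-1-one | COc1cc(CC(=O)c2ccc(OC)cc2OC)cc(OC)c1
F2 | step 4 | (3-bromo-2-chloro-6-methoxyphenyl)lithium | COc1ccc(Br)c(Cl)c1[Li]
F3 | step 4 | 1-bromo-2-chloro-3-iodo-4-methoxybenzene | COc1ccc(Br)c(Cl)c1I
F4 | step 4 | (±)-2-(3-bromo-2-chloro-6-methoxyphenyl)-1-(2,4-dimethoxyphenyl)-2-(3,5-dimethoxyphenyl)ethan-1-one | COc1ccc(Br)c(Cl)c1C(c1cc(OC)cc(OC)c1)C(=O)c1ccc(OC)cc1OC
F5 | step 4 | (1R,2R)-2-(3-bromo-2-chloro-6-methoxyphenyl)-1-(2,4-dimethoxyphenyl)-2-(3,5-dimethoxyphenyl)ethan-1-ol | COc1ccc(Br)c(Cl)c1[C@@H](c1cc(OC)cc(OC)c1)[C@@H](O)c1ccc(OC)cc1OC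
F6 | step 4 | lithium (1R,2R)-2-(2-chloro-3-lithio-6-methoxyphenyl)-1-(2,4-dimethoxyphenyl)-2-(3,5-dimethoxyphenyl)ethan-1-olate | COc1ccc([Li])c(Cl)c1[C@@H](c1cc(OC)cc(OC)c1)[C@@H](O[Li])c1ccc(OC)cc1OC
F7 | step 3 | (1S,2S)-2-(2-chloro-6-methoxyphenyl)-1-(2,4-dimethoxyphenyl)-2-(3,5-dimethoxyphenyl)ethan-1-ol | COc1cccc(Cl)c1[C@H](c1cc(OC)cc(OC)c1)[C@H](O)c1ccc(OC)cc1OC
F0 | step 11 | none | none
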